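Elm held 0.0510 M of G beyond its E, one to one, and ash 0 M, so I reckoned from that excess.

| setting | east | west | ash | elm |
|---|---|---|---|---|
| G | 0.048 M | 0.14 M | 0.071 M | 0.071 M |
| E | 0.071 M | 0.071 M | 0.0710 M | 0.0200 M |
| remark | run made earlier | run made earlier |  |  |
| time |  |  | 1.0 h | 1.5 h |

- east (time / min: L / %, G / %): 3.00: 0.3, 65.5; 10.0: 4.5, 31.2; 15.0: 4.8, 20.6; 25.0: 8.7, 12.9; 40.0: 16.2, 5.1
- west (time / min: L / %, G / %): 3.00: 0.9, 70.0; 10.0: 2.4, 51.2; 15.0: 3.7, 45.6; 25.0: 4.0, 38.5; 40.0: 8.0, 34.3

(each reading ± 1 percentage point)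

- a reading or a percentage of L counts all its forms, free or not

* the winner by amount of L, in percent of the G charged; "neither" if no more than 2 percentage points parts them (ash / elm / neither)
* how much L is there at the end, in percent of the G charged: ash
* how much L is there at the end, in percent of the G charged: elm

L “keeps rising after most of the G has gone”, so G and E first fill a store that turns slowly into L. In west, G gone by 25.0 min was 0.0861 M, more than the E charged, so I took the extra G to be eating the store, one store unit per extra G. East, with more E than G, gave the step to L.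

West, 15.0 min to 40.0 min: G fell 6.33 × 10⁻⁴ M min⁻¹; store 0.0503 M, cG 0.0539 M; kG = 0.233 M⁻¹ min⁻¹

East, 10.0 min to 40.0 min: L rose 1.87 × 10⁻⁴ M min⁻¹; store 0.0376 M; kL = 0.00497 min⁻¹

These are readings, with their scatter. My carried quantity is the branch share, the part of the store reaching L with excess G present, kL/(kL + kG·excess), a selectivity: 29.5% for elm.

Two extremes bound elm. If the excess G were idle, L would reach 10.2%; if it ate the store at once, none. The real flask lies between: the lifetime against G, 84.2 min, is shorter than that towards L, 201 min, and the run lasted 90 min.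

Elm: store lifetime 59.2 min; L = 6.48%

Ash has no excess, so I placed it between east's 16.2% at 40.0 min and a full-store ceiling of 25.8%.

The forecast said ash, 20% and 11%; my elm figure is lower.

The flask gave ash: ash 18.4%, elm 5.50%.

    G + E → D (k = 150 M⁻¹ h⁻¹)
    D ⇌ L (K = 0.710, k = 0.460 h⁻¹)
    G + D → Q (k = 15.0 M⁻¹ h⁻¹)
    2 E → Z (k = 12.0 M⁻¹ h⁻¹)
    E + L ⇌ J, settled at all times (K = 7.10 M⁻¹)

The store is D. In elm at 1.50 h, Q held 28.4%, two G each, so L was 27.9% of L plus eaten D, against the share of 29.5%. A neighbouring flask is elm with 0.18 M of G, so E stood at 0.111 equiv. Its excess of 0.160 M gives a share of 11.8%, a lifetime of 23.6 min and L of 1.28%. The flask held Q at 19.1% and L at 0.980%.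

(The earlier runs and the new flask are simulated from invented constants, noise included.)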